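## Analysis of the target

The target 21 is a chalcone. Ring B is a 4-hydroxyphenyl group; ring A is a phloroglucinol nucleus that carries the (E)-cinnamoyl ketone at C8 and is fused to a 2,2-dimethyl-3-hydroxydihydropyran (chroman numbering: O1, C2 with the two methyl groups, carbinol C3, benzylic C4, aromatic C4a to C8a, free hydroxyls on C5 and C7). There is one stereocentre, C3, of S configuration. It lies between the quaternary C2 and the C4 methylene, with no neighbouring stereocentre to relay from, so it must be set by absolute control. The sensitive groups are the enone (reducible, open to conjugate addition, and able to take up the C7 hydroxyl to give a flavanone), the electron-rich ring A, the tertiary alkyl aryl ether O1–C2, and four hydroxyls. The main difficulty is regiochemical: the three oxygens of ring A are equivalent in any simple precursor, yet one must become O1, and the acyl group must go to C8 and not C6. The strategy rests on the array O1–C8a–C4a–C4, which is the skeleton of an ortho-quinone methide, and on C3 with its oxygen, which is the α-carbon of a glycolic acid derivative; C2 is then a carboxyl carbon that can later take the two methyl groups. Joining these two pieces under a chiral Lewis base makes the heterocycle as a 3-alkoxydihydrocoumarin and sets C3 in the same operation.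

## Retrosynthetic reasoning

The last disconnection cuts four oxygen–benzyl bonds: 21 comes from the tetrabenzyl ether 20. One kind of protecting group on all four oxygens means one final operation, and benzyl ethers tolerate everything before it (carbonate base, organocerium and organolithium reagents, sulfonic acid). The enone rules out hydrogenolysis, so the forward step must be a cold Lewis-acid cleavage with a cation scavenger that spares the alkene, the ketone and the O1–C2 ether.

Compound 20 is cut at the C8–carbonyl bond into the aryllithium 19 and the N-methoxy-N-methylamide 18. This brings in the whole cinnamoyl unit, ring B included, in one C–C bond formation at a ring carbon fixed beforehand. An electrophilic acylation of ring A would have to choose between C6 and C8 under conditions the ethers would not survive. Amide 18 is cut at its alkene into aldehyde 16 and phosphonate 17, so the E geometry is settled before the coupling.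

Aryllithium 19 goes back through bromide 15 to chroman 14 (C8–Br bond). The forward bromination must distinguish C8, between the ring oxygen and one benzyloxy group, from C6, between two benzyloxy groups.

Chroman 14 is opened at O1–C2 to the phenolic tertiary alcohol 13, and the two C2–methyl bonds of 13 are cut to reach lactone 11 by way of ketone 12. This traces the quaternary carbon back to a carbonyl carbon. The forward direction needs two methyl additions by a reagent of low basicity, so that neither 11 nor 12 is enolised at C3, and then an acid-induced closure of the phenol onto the tertiary carbinol in which no bond to C3 is broken.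

Lactone 11 is cut at C3–C4 and at O1–C2 into the quinone methide 10 and the activated glycolate ester 9. This is the central disconnection: both fragments are achiral, and the ring and the stereocentre arise together under a chiral isothiourea catalyst. C4 carries two hydrogens, so only one stereochemical element has to be controlled. Only one phenol is free, so the oxygen that becomes O1 is decided before the ring forms.

Quinone methide 10 cannot be stored and is released in the flask from sulfone 6. Compound 6 goes back to sulfinate 5 and benzylic alcohol 4, 4 to aldehyde 3, and 3 to 2,4,6-trihydroxybenzaldehyde 1 and benzyl bromide 2. The formyl carbon of 1 is C4 of the target, so it marks the ring carbon that becomes C4a. Ester 9 comes from acid 7 and 4-nitrophenol 8.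

## Alternatives that were turned down

Alternative 1: Here ring A is made last, by cutting C7–C8. The precursor A2 is a chiral 3-silyloxy-2,2-dimethyldihydropyran. Its enol ether carbon (the future C8a) carries a CH2–CO–CH=CH–aryl arm, and the neighbouring carbon (the future C4a) carries a β-keto methyl ester arm. A magnesium alkoxide base would form the C8 carbanion, which attacks the ester, closes the ring and aromatises to A1 by loss of methanol and enolisation.
- For it: ring A emerges with the C5 and C7 hydroxyls free and the cinnamoyl group already at C8, so neither the regiochemistry of acylation nor ring-A protection arises. The endgame removes only a silyl ether and an acetal. On these points it is stronger than the chosen route.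
- Against it: the key step creates no stereocentre, so C3 must be set earlier and carried through a long synthesis of A2, a tricarbonyl enol ether that also contains an enone. The most acidic site of A2 is the methylene between ketone and ester (C6), not C8. Its enolate deactivates the ester towards the Claisen closure, and it can instead close onto the cinnamoyl ketone in an aldol mode (a six-membered ring of the wrong constitution) or add to the enone.
- Comparison: the chosen strategy pays with a protected endgame and a late C8 functionalisation, but it starts from stable aromatic compounds, sets C3 in the ring-forming step itself, and is much shorter.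

Alternative 2: Ring A is assembled from the cyclobutenone A4 and the siloxyalkyne A5, which already holds C3 as an acetonide. Heating runs ring opening to a vinylketene, (2+2) addition to the alkyne, a second ring opening and a 6π closure (Danheiser benzannulation), forming C4a–C8a, C5–C6 and C8–C8a and giving A3.
- For it: the three oxygens come out mutually differentiated (free hydroxyl at C8a, silyl ether at C5, ethyl ether at C7) in one regiodefined step, and the free hydroxyl is the one that becomes O1. On this point it is stronger than a selective dibenzylation of 1.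
- Against it: this differentiation is not needed here, because 1 already carries the C4 carbon and its oxygens are equivalent until that carbon is used. A5 needs its own asymmetric step and a homologation to the ynol ether. After A3 the pyran ring still has to be closed at the tertiary carbon (the same cationic closure as in step 7 below), C8 still has to be acylated, and an ethyl aryl ether must finally be cleaved under harsher conditions than a benzyl ether.
- Comparison: the route would be longer and would spread its risk over several steps. The chosen strategy gives up built-in differentiation and offers one catalytic step that makes the ring and the stereocentre.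

Alternative 3: The cut is at C4–C4a. The precursor A7 is a 1,1-dimethylglycidyl ether of a symmetric 3,5-bis(benzyloxy)phenyl unit. On Lewis-acid activation the ortho carbon of the arene attacks the epoxide methylene (6-endo with respect to the epoxide), closing the pyran to A6.
- For it: A6 already has O1–C2 and the gem-dimethyl group, so the lactone-to-gem-dimethyl conversion and the tertiary closure (steps 6 and 7 below) fall away. Both ortho positions are equivalent. The C3 hydroxyl comes out free, so no alkyl benzyl ether needs cleaving at the end. On step count after the key step and on the final deprotection it is stronger than the chosen route.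
- Against it: the difficulty moves into A7. Its alkene precursor is a tertiary allyl ether of a very electron-rich phenol and is prone to aromatic Claisen rearrangement. Enantioselective epoxidation of a monosubstituted terminal alkene is poorly served, so a dihydroxylation and closure sequence of uncertain selectivity, or a resolution, would be needed. In the key step the Lewis acid can ionise the tertiary C–O bond or open the epoxide at its internal carbon (a 5-exo closure to a dihydrobenzofuran), and the nucleophilic ring can react intermolecularly.
- Comparison: the chosen route is longer after its key step, but its stereocentre comes from a catalyst-controlled C–C bond formation with a clear model, and its ring closure has no regiochemical alternative.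

Key step: step 5

Assumption: the facial sense of the isothiourea is taken from the usual face-shielding model, by which the (2S,3R) catalyst should give (S)-11; if it ran the other way, the (2R,3S) catalyst would be used with no other change.

## Route

Step 1
Reactants: 1 2,4,6-trihydroxybenzaldehyde; 2 benzyl bromide
Product: 3 2,4-bis(benzyloxy)-6-hydroxybenzaldehyde
Conditions: 2 (2.1 equiv), K2CO3, DMF, 0 °C to rt
Reagents that add atoms: none
Why: Williamson etherification; the C4 hydroxyl and one ortho hydroxyl are alkylated, while the remaining ortho hydroxyl is hydrogen-bonded to the formyl oxygen, is the least nucleophilic, and should stay free.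

Step 2
Reactants: 3 2,4-bis(benzyloxy)-6-hydroxybenzaldehyde
Product: 4 3,5-bis(benzyloxy)-2-(hydroxymethyl)phenol
Conditions: NaBH4, THF/MeOH, 0 °C; cold aqueous NH4Cl; crude product used at once
Reagents that add atoms: none
Why: Borohydride reduction of an aryl aldehyde; the low temperature and near-neutral quench are chosen because this electron-rich salicyl alcohol ionises easily.

Step 3
Reactants: 4 3,5-bis(benzyloxy)-2-(hydroxymethyl)phenol; 5 sodium p-toluenesulfinate
Product: 6 3,5-bis(benzyloxy)-2-[(4-methylbenzenesulfonyl)methyl]phenol
Conditions: 5 (2 equiv), HCO2H, THF/H2O, rt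
Reagents that add atoms: none
Why: Acid-promoted ionisation of the benzylic alcohol and capture of the stabilised cation at sulfur by the sulfinate (substitution of the unimolecular type); excess sulfinate should outrun self-condensation of the arene.

Step 4
Reactants: 7 benzyloxyacetic acid; 8 4-nitrophenol
Product: 9 4-nitrophenyl benzyloxyacetate
Conditions: EDCI·HCl, DMAP (cat.), CH2Cl2, 0 °C to rt
Reagents that add atoms: none
Why: Steglich esterification; the electron-poor aryl ester is reactive enough to acylate an isothiourea and releases an aryloxide that can act as the base in the next step.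

Step 5
Reactants: 6 3,5-bis(benzyloxy)-2-[(4-methylbenzenesulfonyl)methyl]phenol; 9 4-nitrophenyl benzyloxyacetate
Product: 11 (S)-3,5,7-tris(benzyloxy)chroman-2-one, via ortho-quinone methide 10 (not isolated)
Conditions: 9 (1.5 equiv), (2S,3R)-HyperBTM [(2S,3R)-3-isopropyl-2-phenyl-3,4-dihydro-2H-benzo[4,5]thiazolo[3,2-a]pyrimidine] (10 mol %), Cs2CO3, 4 Å molecular sieves, CH2Cl2, 0 °C to rt
Reagents that add atoms: none
Why: Cs2CO3 deprotonates the phenol of 6 and 1,4-elimination of p-toluenesulfinate releases the quinone methide 10 slowly, so that its stationary concentration stays low. The isothiourea is acylated by 9, and the expelled 4-nitrophenoxide removes the α-proton to give the (Z)-ammonium enolate, which is held coplanar with the catalyst by the 1,5 oxygen-to-sulfur contact. Conjugate addition of the enolate carbon to the exocyclic methide carbon forms C3–C4 and restores the aromaticity of ring A, and the phenoxide so released attacks the acyl isothiouronium carbonyl in a 6-exo-trig closure that forms O1–C2 and frees the catalyst. The closest known reaction type is the Lewis-base-catalysed (isothiourea or carbene) formal (4+2) annulation of C1 enolate equivalents with quinone methides generated in situ, which gives 3-substituted dihydrocoumarins; α-alkoxy acyl donors are established in the related tertiary-amine ketene-enolate chemistry. C3 is the only new stereocentre and is controlled by the catalyst alone: the pseudoaxial phenyl group next to the acylated nitrogen covers one enolate face and the methide adds to the other, which for the (2S,3R) catalyst should be the face leading to (S). Because the methide carbon carries two hydrogens, no diastereoselectivity is needed, only this facial selectivity. Regiochemistry is fixed by the substrate, since 6 has one free phenol and only that oxygen can become O1.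

Step 6
Reactants: 11 (S)-3,5,7-tris(benzyloxy)chroman-2-one
Product: 13 3,5-bis(benzyloxy)-2-[(2S)-2-(benzyloxy)-3-hydroxy-3-methylbutyl]phenol, via methyl ketone 12 (not isolated)
Conditions: MeLi/CeCl3 (MeCeCl2, 4 equiv), THF, −78 to 0 °C; aqueous NH4Cl
Reagents that add atoms: methyllithium, C[Li] (delivered as dichloro(methyl)cerium, C[Ce](Cl)Cl)
Why: Organocerium double addition to an aryl lactone; the first addition opens the ring to the ketone 12 as its phenoxide and the second gives the tertiary alkoxide, and the low basicity of the cerium reagent should prevent enolisation of 11 and 12, so that C3 keeps its configuration.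

Step 7
Reactants: 13 3,5-bis(benzyloxy)-2-[(2S)-2-(benzyloxy)-3-hydroxy-3-methylbutyl]phenol
Product: 14 (S)-3,5,7-tris(benzyloxy)-2,2-dimethylchromane
Conditions: p-TsOH·H2O (10 mol %), toluene, 50 °C
Reagents that add atoms: none
Why: Acid-catalysed cycloetherification through the tertiary carbocation, which the phenol oxygen captures in a six-membered closure (O1–C2); no bond to C3 is broken, so its configuration is retained, and both ring carbons ortho to the side chain are substituted, so C-alkylation cannot compete.

Step 8
Reactants: 14 (S)-3,5,7-tris(benzyloxy)-2,2-dimethylchromane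
Product: 15 (S)-3,5,7-tris(benzyloxy)-8-bromo-2,2-dimethylchromane
Conditions: NBS (1.0 equiv), CH2Cl2, −78 to −20 °C
Reagents that add atoms: N-bromosuccinimide, O=C1CCC(=O)N1Br
Why: Electrophilic aromatic bromination; C8 is flanked by the ring oxygen, whose alkyl group is tied back and whose lone pair is held in conjugation, whereas C6 lies between two freely rotating benzyloxy groups, and 5,7-dialkoxy flavans monobrominate at C8 for the same reason.

Step 9
Reactants: 16 4-(benzyloxy)benzaldehyde; 17 diethyl [2-(methoxy(methyl)amino)-2-oxoethyl]phosphonate
Product: 18 (E)-3-[4-(benzyloxy)phenyl]-N-methoxy-N-methylprop-2-enamide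
Conditions: NaH, THF, 0 °C to rt
Reagents that add atoms: none
Why: Horner–Wadsworth–Emmons olefination with a stabilised phosphonate anion, which should give the E alkene under thermodynamic control of the elimination.

Step 10
Reactants: 15 (S)-3,5,7-tris(benzyloxy)-8-bromo-2,2-dimethylchromane; 18 (E)-3-[4-(benzyloxy)phenyl]-N-methoxy-N-methylprop-2-enamide
Product: 20 (E)-3-[4-(benzyloxy)phenyl]-1-[(3S)-3,5,7-tris(benzyloxy)-2,2-dimethylchroman-8-yl]prop-2-en-1-one, via aryllithium 19 (not isolated)
Conditions: n-BuLi, THF, −78 °C; then 18, −78 to 0 °C; aqueous NH4Cl
Reagents that add atoms: none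
Why: Bromine–lithium exchange followed by 1,2-addition of the hard aryllithium to the N-methoxy-N-methylamide (Weinreb ketone synthesis); the chelated tetrahedral adduct holds until work-up, so no second addition occurs, and the alkene geometry is untouched.

Step 11
Reactants: 20 (E)-3-[4-(benzyloxy)phenyl]-1-[(3S)-3,5,7-tris(benzyloxy)-2,2-dimethylchroman-8-yl]prop-2-en-1-one
Product: 21 (E)-1-[(3S)-3,5,7-trihydroxy-2,2-dimethylchroman-8-yl]-3-(4-hydroxyphenyl)prop-2-en-1-one
Conditions: BCl3 (excess), pentamethylbenzene, CH2Cl2, −78 to −30 °C; MeOH quench
Reagents that add atoms: none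
Why: Lewis-acid debenzylation of three aryl benzyl ethers and one alkyl benzyl ether; pentamethylbenzene traps the benzyl cations without binding boron, which should keep them off ring A, and the method does not reduce the enone.

## Compound list

1 | 2,4,6-trihydroxybenzaldehyde | O=Cc1c(O)cc(O)cc1O | starting material
2 | benzyl bromide | BrCc1ccccc1 | starting material
3 | 2,4-bis(benzyloxy)-6-hydroxybenzaldehyde | O=Cc1c(O)cc(OCc2ccccc2)cc1OCc1ccccc1 | intermediate
4 | 3,5-bis(benzyloxy)-2-(hydroxymethyl)phenol | OCc1c(O)cc(OCc2ccccc2)cc1OCc1ccccc1 | intermediate
5 | sodium p-toluenesulfinate | Cc1ccc(cc1)S(=O)[O-].[Na+] | starting material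
6 | 3,5-bis(benzyloxy)-2-[(4-methylbenzenesulfonyl)methyl]phenol | Cc1ccc(cc1)S(=O)(=O)Cc1c(O)cc(OCc2ccccc2)cc1OCc1ccccc1 | intermediate
7 | benzyloxyacetic acid | OC(=O)COCc1ccccc1 | starting material
8 | 4-nitrophenol | Oc1ccc(cc1)[N+](=O)[O-] | starting material
9 | 4-nitrophenyl benzyloxyacetate | O=C(COCc1ccccc1)Oc1ccc(cc1)[N+](=O)[O-] | intermediate
10 | 3,5-bis(benzyloxy)-6-methylidenecyclohexa-2,4-dien-1-one (ortho-quinone methide, formed in the flask) | C=C1C(=O)C=C(OCc2ccccc2)C=C1OCc1ccccc1 | intermediate
11 | (S)-3,5,7-tris(benzyloxy)chroman-2-one | O=C1Oc2cc(OCc3ccccc3)cc(OCc3ccccc3)c2C[C@@H]1OCc1ccccc1 | intermediate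
12 | (3S)-3-(benzyloxy)-4-[2,4-bis(benzyloxy)-6-hydroxyphenyl]butan-2-one (formed in the flask as its phenoxide) | CC(=O)[C@@H](OCc1ccccc1)Cc1c(O)cc(OCc2ccccc2)cc1OCc1ccccc1 | intermediate
13 | 3,5-bis(benzyloxy)-2-[(2S)-2-(benzyloxy)-3-hydroxy-3-methylbutyl]phenol | CC(C)(O)[C@@H](OCc1ccccc1)Cc1c(O)cc(OCc2ccccc2)cc1OCc1ccccc1 | intermediate
14 | (S)-3,5,7-tris(benzyloxy)-2,2-dimethylchromane | CC1(C)Oc2cc(OCc3ccccc3)cc(OCc3ccccc3)c2C[C@@H]1OCc1ccccc1 | intermediate
15 | (S)-3,5,7-tris(benzyloxy)-8-bromo-2,2-dimethylchromane | CC1(C)Oc2c(c(OCc3ccccc3)cc(OCc3ccccc3)c2Br)C[C@@H]1OCc1ccccc1 | intermediate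
16 | 4-(benzyloxy)benzaldehyde | O=Cc1ccc(OCc2ccccc2)cc1 | starting material
17 | diethyl [2-(methoxy(methyl)amino)-2-oxoethyl]phosphonate | CCOP(=O)(CC(=O)N(C)OC)OCC | starting material
18 | (E)-3-[4-(benzyloxy)phenyl]-N-methoxy-N-methylprop-2-enamide | CON(C)C(=O)/C=C/c1ccc(OCc2ccccc2)cc1 | intermediate
19 | [(3S)-3,5,7-tris(benzyloxy)-2,2-dimethylchroman-8-yl]lithium (formed in the flask) | CC1(C)Oc2c(c(OCc3ccccc3)cc(OCc3ccccc3)c2[Li])C[C@@H]1OCc1ccccc1 | intermediate
20 | (E)-3-[4-(benzyloxy)phenyl]-1-[(3S)-3,5,7-tris(benzyloxy)-2,2-dimethylchroman-8-yl]prop-2-en-1-one | CC1(C)Oc2c(c(OCc3ccccc3)cc(OCc3ccccc3)c2C(=O)/C=C/c2ccc(OCc3ccccc3)cc2)C[C@@H]1OCc1ccccc1 | intermediate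
21 | (E)-1-[(3S)-3,5,7-trihydroxy-2,2-dimethylchroman-8-yl]-3-(4-hydroxyphenyl)prop-2-en-1-one | CC1(C)Oc2c(c(O)cc(O)c2C(=O)/C=C/c2ccc(O)cc2)C[C@@H]1O | target

## Step count and least certain steps

Total: 11 steps. Longest linear sequence: 9 steps (steps 1, 2, 3, 5, 6, 7, 8, 10, 11); steps 4 and 9 prepare the two side fragments.

**Step 5 (key step).** Three processes can go wrong.
- Enolisation of the α-alkoxy acyl isothiouronium ion may be slow compared with the aryl- and alkenylacetyl donors usual in this catalysis. The electron-rich quinone methide would then be consumed by self-condensation, by reversible capture by 4-nitrophenoxide or water, or the phenol of 6 would simply be O-acylated.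
- The lactone has an acidic C3–H and is itself an aryl ester, so base-induced epimerisation or reopening by the catalyst could erode the enantiomeric purity.
- The facial sense rests on a model.

Fallback, setting out from 6 and 7 and returning at 11: the stereocentre is set by a chiral auxiliary instead of a catalyst. Acid 7 is attached through its mixed pivalic anhydride to lithiated (R)-4-benzyloxazolidin-2-one to give (R)-4-benzyl-3-[(benzyloxy)acetyl]oxazolidin-2-one F1. Its chelated (Z)-sodium enolate (NaHMDS, THF, −78 °C) is combined with 10, released from 6 by a second equivalent of NaHMDS. Addition anti to the benzyl group of the auxiliary should give the phenoxide of (R)-4-benzyl-3-[(2S)-2-(benzyloxy)-3-[2,4-bis(benzyloxy)-6-hydroxyphenyl]propanoyl]oxazolidin-2-one F2. On warming this closes onto the imide carbonyl, expels the auxiliary and gives 11.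

**Step 7.** The tertiary cation sits next to a carbon that bears hydrogen and an ether oxygen. A 1,2-hydride shift (pinacol-type rearrangement) or elimination towards C3 would destroy the stereocentre, and acid could also cause benzyl migration on ring A.

Fallback, setting out from 11 and returning at 14 (it replaces steps 6 and 7): the second methyl group is delivered after O1–C2 exists, so no open tertiary cation is involved. Lactone 11 is opened with N,O-dimethylhydroxylamine hydrochloride and AlMe3 to (S)-2-(benzyloxy)-3-[2,4-bis(benzyloxy)-6-hydroxyphenyl]-N-methoxy-N-methylpropanamide F3. MeMgBr converts it into ketone 12, which equilibrates with its cyclic hemiketal (3S)-3,5,7-tris(benzyloxy)-2-methylchroman-2-ol F4. AlMe3 with TMSOTf in CH2Cl2 at −78 °C ionises the hemiketal at C2 to an oxygen-stabilised cation and transfers a methyl group to give 14.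

**Step 11.** Three things can go wrong.
- Boron bound to the C8 carbonyl can assist ionisation of the O1–C2 tertiary ether.
- The alkyl benzyl ether at C3 cleaves more slowly than the aryl ethers. The warming it needs may allow addition of HCl to the enone or closure of the C7 hydroxyl onto it.
- Benzyl cations may alkylate ring A if trapping is incomplete.

Fallback, setting out from 14 and returning at 21: the benzyl groups are exchanged for methoxymethyl groups before the enone exists, so the last step is a mild Brønsted-acid acetal cleavage.
- Hydrogenolysis of 14 (H2, Pd/C, EtOAc) gives (S)-2,2-dimethylchromane-3,5,7-triol F5.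
- MOMCl and NaH give (S)-3,5,7-tris(methoxymethoxy)-2,2-dimethylchromane F6.
- NBS gives (S)-8-bromo-3,5,7-tris(methoxymethoxy)-2,2-dimethylchromane F7.
- n-BuLi gives [(3S)-3,5,7-tris(methoxymethoxy)-2,2-dimethylchroman-8-yl]lithium F8.
- F8 is acylated by (E)-N-methoxy-3-[4-(methoxymethoxy)phenyl]-N-methylprop-2-enamide F9 (from 4-(methoxymethoxy)benzaldehyde and 17 as in step 9) to give (E)-3-[4-(methoxymethoxy)phenyl]-1-[(3S)-3,5,7-tris(methoxymethoxy)-2,2-dimethylchroman-8-yl]prop-2-en-1-one F10.
- HCl in MeOH at rt to 40 °C removes the four acetals and gives 21.

**Step 10.** The aryllithium has two ortho substituents and may add slowly, so that conjugate addition to the cinnamoyl amide competes. On warming, proton transfer from the benzylic CH2 of the neighbouring ether would quench it.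

Fallback, setting out from 19 and returning at 20: 19 is acylated with N-methoxy-N-methylacetamide to give 1-[(3S)-3,5,7-tris(benzyloxy)-2,2-dimethylchroman-8-yl]ethan-1-one F11. A Claisen–Schmidt condensation of F11 with aldehyde 16 (KOH, EtOH, rt) then builds the enone of 20 with E geometry.

**Step 2.** The borate of the electron-rich salicyl alcohol can lose its benzylic oxygen, after which hydride adds to the resulting methide (over-reduction of the benzylic position). The alcohol can also oligomerise on concentration.

Fallback, setting out from 3 and returning at 6: the benzylic oxygen is avoided altogether. Reductive amination of 3 (Me2NH, NaBH(OAc)3, 1,2-dichloroethane) gives 3,5-bis(benzyloxy)-2-[(dimethylamino)methyl]phenol F12. MeI gives [2,4-bis(benzyloxy)-6-hydroxybenzyl]trimethylammonium iodide F13. Sulfinate 5 in aqueous DMF then displaces trimethylamine, by way of 10, to give 6.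

## Further compounds

F1 | step 5 | (R)-4-benzyl-3-[(benzyloxy)acetyl]oxazolidin-2-one | O=C(COCc1ccccc1)N1[C@H](Cc2ccccc2)COC1=O
F2 | step 5 | (R)-4-benzyl-3-[(2S)-2-(benzyloxy)-3-[2,4-bis(benzyloxy)-6-hydroxyphenyl]propanoyl]oxazolidin-2-one | O=C([C@@H](OCc1ccccc1)Cc1c(O)cc(OCc2ccccc2)cc1OCc1ccccc1)N1[C@H](Cc2ccccc2)COC1=O
F3 | step 7 | (S)-2-(benzyloxy)-3-[2,4-bis(benzyloxy)-6-hydroxyphenyl]-N-methoxy-N-methylpropanamide | CON(C)C(=O)[C@@H](OCc1ccccc1)Cc1c(O)cc(OCc2ccccc2)cc1OCc1ccccc1
F4 | step 7 | (3S)-3,5,7-tris(benzyloxy)-2-methylchroman-2-ol (both C2 epimers) | CC1(O)Oc2cc(OCc3ccccc3)cc(OCc3ccccc3)c2C[C@@H]1OCc1ccccc1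
F5 | step 11 | (S)-2,2-dimethylchromane-3,5,7-triol | CC1(C)Oc2cc(O)cc(O)c2C[C@@H]1O
F6 | step 11 | (S)-3,5,7-tris(methoxymethoxy)-2,2-dimethylchromane | CC1(C)Oc2cc(OCOC)cc(OCOC)c2C[C@@H]1OCOC
F7 | step 11 | (S)-8-bromo-3,5,7-tris(methoxymethoxy)-2,2-dimethylchromane | CC1(C)Oc2c(c(OCOC)cc(OCOC)c2Br)C[C@@H]1OCOC
F8 | step 11 | [(3S)-3,5,7-tris(methoxymethoxy)-2,2-dimethylchroman-8-yl]lithium | CC1(C)Oc2c(c(OCOC)cc(OCOC)c2[Li])C[C@@H]1OCOC
F9 | step 11 | (E)-N-methoxy-3-[4-(methoxymethoxy)phenyl]-N-methylprop-2-enamide | CON(C)C(=O)/C=C/c1ccc(OCOC)cc1
F10 | step 11 | (E)-3-[4-(methoxymethoxy)phenyl]-1-[(3S)-3,5,7-tris(methoxymethoxy)-2,2-dimethylchroman-8-yl]prop-2-en-1-one | CC1(C)Oc2c(c(OCOC)cc(OCOC)c2C(=O)/C=C/c2ccc(OCOC)cc2)C[C@@H]1OCOC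
F11 | step 10 | 1-[(3S)-3,5,7-tris(benzyloxy)-2,2-dimethylchroman-8-yl]ethan-1-one | CC1(C)Oc2c(c(OCc3ccccc3)cc(OCc3ccccc3)c2C(C)=O)C[C@@H]1OCc1ccccc1
F12 | step 2 | 3,5-bis(benzyloxy)-2-[(dimethylamino)methyl]phenol | CN(C)Cc1c(O)cc(OCc2ccccc2)cc1OCc1ccccc1
F13 | step 2 | [2,4-bis(benzyloxy)-6-hydroxybenzyl]trimethylammonium iodide | C[N+](C)(C)Cc1c(O)cc(OCc2ccccc2)cc1OCc1ccccc1.[I-]
A1 | alternative 1 | (E)-1-[(3S)-3-(tert-butyldimethylsilyloxy)-5,7-dihydroxy-2,2-dimethylchroman-8-yl]-3-[4-(methoxymethoxy)phenyl]prop-2-en-1-one | CC1(C)Oc2c(c(O)cc(O)c2C(=O)/C=C/c2ccc(OCOC)cc2)C[C@@H]1O[Si](C)(C)C(C)(C)C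
A2 | alternative 1 | methyl 3-[(3S)-3-(tert-butyldimethylsilyloxy)-6-{(E)-4-[4-(methoxymethoxy)phenyl]-2-oxobut-3-en-1-yl}-2,2-dimethyl-3,4-dihydro-2H-pyran-5-yl]-3-oxopropanoate | CC1(C)OC(CC(=O)/C=C/c2ccc(OCOC)cc2)=C(C(=O)CC(=O)OC)C[C@@H]1O[Si](C)(C)C(C)(C)C
A3 | alternative 2 | 5-ethoxy-2-{[(4S)-2,2,5,5-tetramethyl-1,3-dioxolan-4-yl]methyl}-3-(triisopropylsilyloxy)phenol | Oc1cc(OCC)cc(O[Si](C(C)C)(C(C)C)C(C)C)c1C[C@@H]1OC(C)(C)OC1(C)C
A4 | alternative 2 | 3-ethoxycyclobut-2-en-1-one | CCOC1=CC(=O)C1
A5 | alternative 2 | triisopropyl({3-[(4S)-2,2,5,5-tetramethyl-1,3-dioxolan-4-yl]prop-1-yn-1-yl}oxy)silane | CC(C)[Si](C(C)C)(C(C)C)OC#CC[C@@H]1OC(C)(C)OC1(C)C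
A6 | alternative 3 | (S)-5,7-bis(benzyloxy)-2,2-dimethylchroman-3-ol | CC1(C)Oc2cc(OCc3ccccc3)cc(OCc3ccccc3)c2C[C@@H]1O
A7 | alternative 3 | (S)-2-{2-[3,5-bis(benzyloxy)phenoxy]propan-2-yl}oxirane | CC(C)(Oc1cc(OCc2ccccc2)cc(OCc2ccccc2)c1)[C@@H]1CO1
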